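Ring C (the hydroxyquinone; abietane numbering, C8/C9 shared with cyclohexenone ring B) is cut at C12–C13 and C8–C14. The key step brings in C13–C14 with its isopropyl group as the lithium enolate of methyl 3-methylbutanoate: Claisen acylation by a CH2COCl arm on C9 forms C12–C13, then the vinylogous enolate closes C8–C14 and aromatises to a resorcinol. It exploits the 1,3-oxygen pattern at C12/C14 flanking C13 and the C7 ketone, which makes C8 nucleophilic. The precursor is a ring-B enone acid chloride carrying both stereocentres (C5, C10). Oxidation at C11 then gives the quinone.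

Key step: step 7

Remark on atom labels: ring B = C5 (CH–isopropenyl), C6, C7 (C=O), C8, C9, C10 (quaternary, CH3 and C1–C3 propanoate chain); ring C = C8, C9, C11 (C=O), C12 (C–OH), C13 (C–isopropyl), C14 (C=O).
Assumption: the chiral imidazolinium salt used with Cu(OTf)2 in step 1 is taken as the enantiomer that leads to 3R-configured 4; its sense of induction for this alkenyl Grignard/α-methyl enone pair is to be confirmed in the first run.

Step 1
Reactants: 1 2-methylcyclohex-2-en-1-one; 2 prop-1-en-2-ylmagnesium bromide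
Product: 4 (2RS,3R)-2-methyl-3-(prop-1-en-2-yl)cyclohexan-1-one, via magnesium enolate 3 (not isolated)
Conditions: Cu(OTf)2 (3 mol %), chiral imidazolinium salt (NHC precursor, 4 mol %), Et2O, −30 °C; 1 M HCl
Reagents that add atoms: prop-1-en-2-ylmagnesium bromide, C=C(C)[Mg]Br
Why: Copper-catalysed asymmetric conjugate addition of an alkenyl Grignard reagent to an α-substituted cyclic enone, in which the copper–NHC complex formed from Cu(OTf)2 and the chiral imidazolinium salt differentiates the enone faces and so sets C5 (3R in 4), while C2 is an inconsequential cis/trans mixture because it becomes the quaternary centre in step 2.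

Step 2
Reactants: 4 (2RS,3R)-2-methyl-3-(prop-1-en-2-yl)cyclohexan-1-one; 5 (S)-1-phenylethan-1-amine; 6 methyl prop-2-enoate
Product: 9 methyl 3-[(1S,6S)-1-methyl-2-oxo-6-(prop-1-en-2-yl)cyclohexyl]propanoate, via ketimine 7 (not isolated), via alkylated ketimine 8 (not isolated)
Conditions: 5, TsOH (cat.), toluene, reflux (Dean–Stark); 6, THF, 50 °C; 20 % aq. AcOH, 25 °C
Reagents that add atoms: methyl prop-2-enoate, C=CC(=O)OC; water, O
Why: Asymmetric Michael addition of a chiral imine through its more substituted secondary enamine tautomer (aza-ene-like transition state), so that the bond forms only at the methyl-bearing α-carbon, anti to the pseudo-axial isopropenyl group and on the face preferred by the (S)-1-phenylethyl auxiliary (matched pair), which sets C10 as S with methyl cis and the propanoate chain trans to isopropenyl; aqueous acid then hydrolyses ketimine 8 to the ketone and returns the amine.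

Step 3
Reactants: 9 methyl 3-[(1S,6S)-1-methyl-2-oxo-6-(prop-1-en-2-yl)cyclohexyl]propanoate
Product: 10 methyl 3-[(1S,6S)-1-methyl-2-oxo-6-(prop-1-en-2-yl)cyclohex-3-en-1-yl]propanoate
Conditions: IBX (2 equiv), DMSO, 70 °C
Reagents that add atoms: none
Why: IBX-mediated α,β-dehydrogenation of a ketone, regiodefined because C10 is quaternary and only C8 carries α-hydrogens, with neither stereocentre enolisable.

Step 4
Reactants: 10 methyl 3-[(1S,6S)-1-methyl-2-oxo-6-(prop-1-en-2-yl)cyclohex-3-en-1-yl]propanoate; 11 tert-butyl acetate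
Product: 13 methyl 3-[(1S,6S)-2-(2-tert-butoxy-2-oxoethyl)-2-hydroxy-1-methyl-6-(prop-1-en-2-yl)cyclohex-3-en-1-yl]propanoate (both C2 epimers), via lithium enolate 12 (not isolated)
Conditions: 11, LiN(iPr)2, THF, −78 °C; then 10, −78 °C; AcOH quench at −78 °C
Reagents that add atoms: tert-butyl acetate, CC(=O)OC(C)(C)C
Why: Kinetic 1,2-addition (aldol type) of a lithium ester enolate to the enone carbonyl, chemoselective over the methyl ester and quenched cold to prevent retro-aldol cleavage and lactonisation of the tertiary alkoxide onto the methyl ester; the new carbinol centre is a mixture of no consequence because it is destroyed in step 5.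

Step 5
Reactants: 13 methyl 3-[(1S,6S)-2-(2-tert-butoxy-2-oxoethyl)-2-hydroxy-1-methyl-6-(prop-1-en-2-yl)cyclohex-3-en-1-yl]propanoate
Product: 14 methyl 3-[(1S,6S)-2-(2-tert-butoxy-2-oxoethyl)-1-methyl-4-oxo-6-(prop-1-en-2-yl)cyclohex-2-en-1-yl]propanoate
Conditions: (C5H5NH)[CrO3Cl] (pyridinium chlorochromate, 2.5 equiv), 4 Å molecular sieves, CH2Cl2, 25 °C
Reagents that add atoms: none
Why: Babler–Dauben oxidative 1,3-transposition of a tertiary allylic alcohol, in which the chromate ester undergoes a [3,3]-sigmatropic shift to C7 and is oxidised there, so that the oxygen arrives at C7 and the acetate arm sits on the enone β-carbon C9.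

Step 6
Reactants: 14 methyl 3-[(1S,6S)-2-(2-tert-butoxy-2-oxoethyl)-1-methyl-4-oxo-6-(prop-1-en-2-yl)cyclohex-2-en-1-yl]propanoate
Product: 15 2-[(5S,6S)-6-(3-methoxy-3-oxopropyl)-6-methyl-3-oxo-5-(prop-1-en-2-yl)cyclohex-1-en-1-yl]acetic acid
Conditions: ZnBr2 (5 equiv), CH2Cl2, 25 °C; H2O
Reagents that add atoms: none
Why: Lewis-acid-mediated cleavage of a tert-butyl ester by loss of 2-methylpropene, selective over the methyl ester and mild enough for the isopropenyl group; the vinylogous β-keto acid is used at once to avoid decarboxylation.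

Step 7
Reactants: 15 2-[(5S,6S)-6-(3-methoxy-3-oxopropyl)-6-methyl-3-oxo-5-(prop-1-en-2-yl)cyclohex-1-en-1-yl]acetic acid; 16 methyl 3-methylbutanoate
Product: 20 methyl 3-[(1S,2S)-5,7-dihydroxy-1-methyl-4-oxo-6-(propan-2-yl)-2-(prop-1-en-2-yl)-1,2,3,4-tetrahydronaphthalen-1-yl]propanoate, via acid chloride 17 (not isolated), via lithium ester enolate 18 (not isolated), via keto ester 19 (not isolated)
Conditions: 1-chloro-N,N,2-trimethylprop-1-en-1-amine (1.1 equiv), CH2Cl2, 0 °C; added to 18 (2.2 equiv, from 16 and LiN(iPr)2, THF, −78 °C); then MeOH, −78 → 50 °C; 1 M HCl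
Reagents that add atoms: methyl 3-methylbutanoate, CC(C)CC(=O)OC
Why: Acid chloride 17 C-acylates the lithium ester enolate 18 at low temperature (crossed Claisen-type acylation, directly or by way of the vinylketene that 17 forms on loss of HCl), which makes C12–C13 and leaves keto ester 19 as its C11-deprotonated anion, whose charge is delocalised through C9=C8 onto the C7 oxygen. After methanol has turned the remaining base into methoxide, C8, the α-carbon of this vinylogous enolate, attacks the ester carbonyl C14 in a 6-(enolexo)-exo-trig Claisen (Dieckmann-type) closure of ring C, methoxide leaves and the triketone tautomerises irreversibly to the resorcinol 20. The closest known reaction types are the acylation of ester enolates by acid chlorides and the biomimetic polyketide-type Claisen cyclisation of polycarbonyl esters to acylresorcinols. No stereocentre is created, since C13 ends up aromatic, and C5 and C10 carry no acidic hydrogen. The step needs C- rather than O-acylation of 18 and ring closure at C8 alone: closure from C11 would give a four-membered ring, from oxygen an eight-membered ring, and from C6 or C13 onto a ketone a bridgehead-olefin bicycle, so the C8–C14 bond is the only strain-free path and aromatisation makes it the thermodynamic sink. The side-chain methyl ester is safe because leaving group and base are both methoxide.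

Step 8
Reactants: 20 methyl 3-[(1S,2S)-5,7-dihydroxy-1-methyl-4-oxo-6-(propan-2-yl)-2-(prop-1-en-2-yl)-1,2,3,4-tetrahydronaphthalen-1-yl]propanoate; 21 dipotassium nitrosodisulfonate (Fremy's salt)
Product: 22 methyl 3-[(1S,2S)-7-hydroxy-1-methyl-4,5,8-trioxo-6-(propan-2-yl)-2-(prop-1-en-2-yl)-1,2,3,4,5,8-hexahydronaphthalen-1-yl]propanoate (CNP0308749.1)
Conditions: K2[ON(SO3)2] (2.5 equiv), KH2PO4 buffer (pH 6), acetone–H2O, 0 → 25 °C
Reagents that add atoms: dipotassium nitrosodisulfonate, [K+].[K+].[O]N(S(=O)(=O)[O-])S(=O)(=O)[O-]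
Why: Teuber oxidation, in which the nitroxyl radical oxidises the C14 phenol and a second equivalent delivers oxygen to the free para position C11 to give the para-quinone with the C12 hydroxyl retained (attack starting at the C12 phenol would give the ortho-quinone tautomer of the same compound), while the isopropenyl group and the ester are inert to this reagent.

**Compound list**
1 | 2-methylcyclohex-2-en-1-one | CC1=CCCCC1=O | starting material
2 | prop-1-en-2-ylmagnesium bromide | C=C(C)[Mg]Br | starting material
3 | bromomagnesium enolate of 4 (bromomagnesium 2-methyl-3-(prop-1-en-2-yl)cyclohex-1-en-1-olate, C3 as in 4) | C=C(C)[C@@H]1CCCC(O[Mg]Br)=C1C | intermediate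
4 | (2RS,3R)-2-methyl-3-(prop-1-en-2-yl)cyclohexan-1-one | C=C(C)[C@@H]1CCCC(=O)C1C | intermediate
5 | (S)-1-phenylethan-1-amine | C[C@H](N)c1ccccc1 | starting material
6 | methyl prop-2-enoate | C=CC(=O)OC | starting material
7 | N-[(S)-1-phenylethyl] ketimine of 4 | C=C(C)[C@@H]1CCCC(=N[C@@H](C)c2ccccc2)C1C | intermediate
8 | N-[(S)-1-phenylethyl] ketimine of 9 | C=C(C)[C@@H]1CCCC(=N[C@@H](C)c2ccccc2)[C@@]1(C)CCC(=O)OC | intermediate
9 | methyl 3-[(1S,6S)-1-methyl-2-oxo-6-(prop-1-en-2-yl)cyclohexyl]propanoate | C=C(C)[C@@H]1CCCC(=O)[C@@]1(C)CCC(=O)OC | intermediate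
10 | methyl 3-[(1S,6S)-1-methyl-2-oxo-6-(prop-1-en-2-yl)cyclohex-3-en-1-yl]propanoate | C=C(C)[C@@H]1CC=CC(=O)[C@@]1(C)CCC(=O)OC | intermediate
11 | tert-butyl acetate | CC(=O)OC(C)(C)C | starting material
12 | lithium 1-tert-butoxyethen-1-olate (lithium enolate of 11) | C=C(O[Li])OC(C)(C)C | intermediate
13 | methyl 3-[(1S,6S)-2-(2-tert-butoxy-2-oxoethyl)-2-hydroxy-1-methyl-6-(prop-1-en-2-yl)cyclohex-3-en-1-yl]propanoate (both C2 epimers) | C=C(C)[C@@H]1CC=CC(O)(CC(=O)OC(C)(C)C)[C@@]1(C)CCC(=O)OC | intermediate
14 | methyl 3-[(1S,6S)-2-(2-tert-butoxy-2-oxoethyl)-1-methyl-4-oxo-6-(prop-1-en-2-yl)cyclohex-2-en-1-yl]propanoate | C=C(C)[C@@H]1CC(=O)C=C(CC(=O)OC(C)(C)C)[C@@]1(C)CCC(=O)OC | intermediate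
15 | 2-[(5S,6S)-6-(3-methoxy-3-oxopropyl)-6-methyl-3-oxo-5-(prop-1-en-2-yl)cyclohex-1-en-1-yl]acetic acid | C=C(C)[C@@H]1CC(=O)C=C(CC(=O)O)[C@@]1(C)CCC(=O)OC | intermediate
16 | methyl 3-methylbutanoate | CC(C)CC(=O)OC | starting material
17 | 2-[(5S,6S)-6-(3-methoxy-3-oxopropyl)-6-methyl-3-oxo-5-(prop-1-en-2-yl)cyclohex-1-en-1-yl]acetyl chloride | C=C(C)[C@@H]1CC(=O)C=C(CC(=O)Cl)[C@@]1(C)CCC(=O)OC | intermediate
18 | lithium 1-methoxy-3-methylbut-1-en-1-olate (lithium enolate of 16) | CC(C)C=C(O[Li])OC | intermediate
19 | methyl 4-[(5S,6S)-6-(3-methoxy-3-oxopropyl)-6-methyl-3-oxo-5-(prop-1-en-2-yl)cyclohex-1-en-1-yl]-3-oxo-2-(propan-2-yl)butanoate (both C2 epimers) | C=C(C)[C@@H]1CC(=O)C=C(CC(=O)C(C(C)C)C(=O)OC)[C@@]1(C)CCC(=O)OC | intermediate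
20 | methyl 3-[(1S,2S)-5,7-dihydroxy-1-methyl-4-oxo-6-(propan-2-yl)-2-(prop-1-en-2-yl)-1,2,3,4-tetrahydronaphthalen-1-yl]propanoate | C=C(C)[C@@H]1CC(=O)c2c(cc(O)c(C(C)C)c2O)[C@@]1(C)CCC(=O)OC | intermediate
21 | dipotassium nitrosodisulfonate (Fremy's salt), K2[ON(SO3)2] | [K+].[K+].[O]N(S(=O)(=O)[O-])S(=O)(=O)[O-] | starting material
22 | methyl 3-[(1S,2S)-7-hydroxy-1-methyl-4,5,8-trioxo-6-(propan-2-yl)-2-(prop-1-en-2-yl)-1,2,3,4,5,8-hexahydronaphthalen-1-yl]propanoate (CNP0308749.1) | C=C(C)[C@@H]1CC(=O)C2=C(C(=O)C(O)=C(C(C)C)C2=O)[C@@]1(C)CCC(=O)OC | target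

Total step count: 8. Longest linear sequence: 8 steps (1 → 22); all other inputs are commercial.

**Steps most likely to fail**

Step 7. Proton transfer or O-acylation may outrun C-acylation of the ester enolate, or the vinylogous enolate may fail to close on the ester and leave open-chain material. The fallback replaces enolate chemistry by a pericyclic sequence. It sets out from 15, which is converted as before into acid chloride 17 and dehydrochlorinated with Et3N in toluene to the vinylketene. This is trapped at 80 °C by 3-methyl-1-[tri(propan-2-yl)silyloxy]but-1-yne F1, made in one flask from ethyl 2-methylpropanoate under Kowalski homologation conditions with iPr3SiCl trapping. Ketene–alkyne [2+2] cycloaddition, 4π ring opening of the cyclobutenone and 6π electrocyclisation (Danheiser benzannulation) should give the monosilyl ether methyl 3-[(1S,2S)-5-hydroxy-1-methyl-4-oxo-6-(propan-2-yl)-2-(prop-1-en-2-yl)-7-[tri(propan-2-yl)silyloxy]-1,2,3,4-tetrahydronaphthalen-1-yl]propanoate F2. Bu4NF/AcOH in THF removes the silyl group and the route is rejoined at 20.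

Step 1. Enantioface discrimination may be poor for an alkenyl Grignard reagent on an α-methyl enone, and 1,2-addition may compete. The fallback gives up catalyst control and sets out from 1 and 2. An achiral addition (CuBr·SMe2 cat., Me3SiCl, THF, −78 °C, then dilute HCl) gives the racemic ketone, that is 4 together with its enantiomer (2RS,3S)-2-methyl-3-(prop-1-en-2-yl)cyclohexan-1-one F3. Step 2 is then run to partial conversion with the same amine 5 as a kinetic resolution. Only the 3R ketone is matched, because acrylate attack anti to isopropenyl coincides with the face preferred by the (S)-auxiliary. Unreacted F3 is removed after hydrolysis and the route is rejoined at 9.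

Step 5. Under the acidic chromium conditions the tertiary allylic carbinol may ionise and dehydrate to a dienyl ester, or lose the acetate arm by retro-aldol cleavage, instead of undergoing the [3,3]-shift. The fallback separates transposition from oxidation and sets out from 13. Catalytic Ph3SiOReO3 in Et2O (−50 → 0 °C) should isomerise it without oxidant to the secondary allylic alcohol methyl 3-[(1S,6S)-2-(2-tert-butoxy-2-oxoethyl)-4-hydroxy-1-methyl-6-(prop-1-en-2-yl)cyclohex-2-en-1-yl]propanoate F4 (both C4 epimers). Dess–Martin periodinane (NaHCO3, CH2Cl2) then oxidises F4 and the route is rejoined at 14.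

**Further compounds**
F1 | step 7 | 3-methyl-1-[tri(propan-2-yl)silyloxy]but-1-yne | CC(C)C#CO[Si](C(C)C)(C(C)C)C(C)C
F2 | step 7 | methyl 3-[(1S,2S)-5-hydroxy-1-methyl-4-oxo-6-(propan-2-yl)-2-(prop-1-en-2-yl)-7-[tri(propan-2-yl)silyloxy]-1,2,3,4-tetrahydronaphthalen-1-yl]propanoate | C=C(C)[C@@H]1CC(=O)c2c(cc(O[Si](C(C)C)(C(C)C)C(C)C)c(C(C)C)c2O)[C@@]1(C)CCC(=O)OC
F3 | step 1 | (2RS,3S)-2-methyl-3-(prop-1-en-2-yl)cyclohexan-1-one | C=C(C)[C@H]1CCCC(=O)C1C
F4 | step 5 | methyl 3-[(1S,6S)-2-(2-tert-butoxy-2-oxoethyl)-4-hydroxy-1-methyl-6-(prop-1-en-2-yl)cyclohex-2-en-1-yl]propanoate (both C4 epimers) | C=C(C)[C@@H]1CC(O)C=C(CC(=O)OC(C)(C)C)[C@@]1(C)CCC(=O)OC
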